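**Remark on numbering:** xanthane numbering is used for every compound: C1 ketol carbon, C2–C4 and C15 butenoyl chain, C5 ester carbon, C6 lactone O‑bearing carbon, C7 ring‑fusion carbon, C8/C9 methylenes, C10 methyl‑bearing carbon, C11–C13 lactone carbons. β is the face of the lactone ring, α the face of H‑6 and H‑7.

## The problem

Compound 16 is a 4,5‑seco‑guaiane (xanthane) lactone. Its cycloheptane (C1, C5–C10) is cis‑fused at C6/C7 to an α‑methyl‑γ‑butyrolactone (O–C6, C12, C11, C7). It carries CH3 on C10, an isobutyrate on C5 and, on C1, a tertiary hydroxyl and an (E)‑but‑2‑enoyl chain.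

Five contiguous ring stereocentres (C10, C1, C5, C6, C7) and C11 must be set. C7 and C10 are cis across the C8–C9 bridge, a 1,4‑relationship that the cheap p‑menthane pool offers only trans.

C1 is the hardest centre. It is fully substituted and lies between C10 (methyl on the β face) and C5 (oxygen on the α face), so a reagent approaching a C1 carbonyl meets one neighbour on each face. C1 can be controlled only while C5 is still sp2, with the C10 methyl as the single adjacent control element.

C5 has its oxygen trans to the oxygens on both neighbours (O1 β, O5 α, O6 β), which is the signature of two inversions at C5.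

The feature on which the key step rests is the C5=C6 double bond of the late acid 13. It lies γ,δ to the carboxyl carbon C12 (C12–C11–C7–C6=C5) and allylic to the C1 hydroxyl. Iodolactonization puts the lactone oxygen on C6 and iodine on C5 in one anti addition, and the C1 hydroxyl, anti to that iodine, can exchange it for the ester with net retention.

The α′‑hydroxy enone (retro‑aldol, α‑ketol shift, conjugate addition), the isobutyrate and the lactone rule out hydrogenation, strong base and hydride once they are present. C10 and C11 must therefore be fixed early and the last steps must be mild.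

## Retrosynthesis

**16 ⇒ 14 (C5–O ester bond).** The isobutyrate is taken off as the nucleophile, not as an acyl group. 16 comes from the 1β,5β‑epoxide 15 by attack of isobutyric acid at C5, and 15 from iodolactone 14 by closure of the C1 hydroxyl on C5. This is preferred to acylating a free C5 alcohol because the two inversions at C5 set O5 trans to both O1 and O6 and no hydroxyl has to be distinguished. The forward reaction must open the epoxide at C5 only, which C1 (quaternary, α to a carbonyl) enforces.

**14 ⇒ 13 (lactone C6–O and C5–I bonds).** Both bonds are cut together as an iodolactonization. The precursor 13 is monocyclic, has no lactone and only the centres C1, C7, C10 and C11. A C5/C6 epoxide route would need face control on a flexible ring, whereas the tethered carboxyl fixes the face by itself. The forward step must close 5‑exo and cis.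

**13 ⇒ 11 (C1–C2 bond).** The butenoyl group is removed as an acyl anion equivalent (lithiated 1‑methoxybuta‑1,3‑diene, via adduct 12). The partner is enone acid 11, whose C5 is sp2, so only the C10 methyl flanks the C1 carbonyl. The alternative order, oxygen on C5 before addition at C1, puts the nucleophile between two opposed neighbours. The addition must occur anti to the C10 methyl.

**11 ⇒ 10 ⇒ 9 ⇒ 8 (C10–H and C11–H bonds, temporary C6–O bond).** C10 and C11 are traced back to alkenes (C9=C10 enone, C11=C13 methylene). The cis C7/C10 relationship needs a face bias that the monocycle lacks. C6 is the β‑carbon of the C1 enone, so the acid can add to it: dienone acid 8 gives the cis‑fused lactone 9, whose convex face directs the hydrogenation to 10, and β‑elimination returns enone 11. This first lactone cannot simply be kept, because C5 would stay a methylene that can no longer be oxidized after C1 is built.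

**8 ⇒ 5 (oxidation level of C12).** The carboxyl is traced back to one methyl of an isopropenyl group (chloride 6, enal 7). The exocyclic methylene is kept because it is the handle for C11.

**5 ⇒ 1 (removal of ring carbon C5).** C10(CH3)–C9–C8–C7(C11) is a p‑menthane fragment: the ring of 5 is the carvone ring plus one carbon between C1 and C6. (R)‑Carvone 1 supplies C7 and ten carbons; the carbon is inserted through silyl dienol ether 2, cyclopropane 3 and chloro ketone 4. Regiochemistry is fixed by the kinetic α′ enolate.

## Roads not taken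

**Alternative 1:** ring‑closing metathesis, cutting C5=C6. Acyclic dienone ester A1 would be closed with the second‑generation Grubbs catalyst to cycloheptenone ester A2, the ester of 11. The cut is sound, but A1 needs three centres (C7, C10, C11) built by separate acyclic methods, one of them an epimerizable α‑methyl ketone, and a 1,4‑relationship without any ring to relay it. The chosen plan takes C7 from carvone and sets C10 and C11 in one hydrogenation.

**Alternative 2:** late insertion of C1 into a six‑membered ring. α′‑Lactonization of the carvone acid and hydrogenation would give keto lactone A3. Addition of a 2‑oxopent‑3‑enoyl anion equivalent gives ketol A4, and an α‑ketol rearrangement with migration of C10 gives the ring‑expanded ketol A5 with C1 complete. The drawbacks are mechanistic. The configuration at C1 depends on whether the O=C–C–O unit reacts s‑cis (chelated) or s‑trans. A six‑to‑seven α‑ketol expansion has no clear driving force. The C5 ketone of A5 would then need hydride from the concave face in the presence of the enone carbonyl.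

**Alternative 3:** (4+3) cycloaddition, cutting C1–C10 and C6–C7. The C1–C5–C6 unit is a dihydroxyacetone; an oxyallyl cation from ester A6, tethered through the future lactone to an (E,E)‑diene, would give cycloadduct A7 with the ring, the lactone and the cis C7/C10 relationship at once. It was set aside because the ester tether prefers the s‑trans form, the acyloxy‑substituted oxyallyl cation is poorly stabilized, and A7 still lacks both C1 substituents. It would end in the same C1 and C5 face problems as Alternative 2.

Key step: step 10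

## Steps

Step 1
Reactants: 1 (R)‑(−)‑carvone
Product: 2 trimethyl{[(3R)-6-methyl-3-(prop-1-en-2-yl)cyclohexa-1,5-dien-1-yl]oxy}silane
Conditions: LiN(iPr)2, THF, −78 °C; Me3SiCl, −78 to 0 °C
Reagents that add atoms: chlorotrimethylsilane C[Si](C)(C)Cl
Why: Kinetic deprotonation of the enone at the α′ methylene (the future C6) gives the cross‑conjugated dienolate, which is silylated on oxygen; the stereocentre (future C7) is untouched and is the only source of chirality of the route.

Step 2
Reactants: 2 trimethyl{[(3R)-6-methyl-3-(prop-1-en-2-yl)cyclohexa-1,5-dien-1-yl]oxy}silane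
Product: 3 trimethyl{[(1R,5R,6S)-2-methyl-5-(prop-1-en-2-yl)bicyclo[4.1.0]hept-2-en-1-yl]oxy}silane
Conditions: Et2Zn, CH2I2, CH2Cl2, 0 °C
Reagents that add atoms: diiodomethane ICI
Why: Simmons–Smith cyclopropanation in the Furukawa variant; the electrophilic zinc carbenoid takes the silyl enol ether double bond in preference to the isopropenyl group and the trisubstituted diene terminus. The new CH2 is the future C5 and the face of addition is without consequence.

Step 3
Reactants: 3 trimethyl{[(1R,5R,6S)-2-methyl-5-(prop-1-en-2-yl)bicyclo[4.1.0]hept-2-en-1-yl]oxy}silane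
Product: 5 (5R)-2-methyl-5-(prop-1-en-2-yl)cyclohepta-2,6-dien-1-one, via β-chloro ketone 4 (not isolated)
Conditions: FeCl3, DMF, 0 °C; then NaOAc, MeOH, 60 °C
Reagents that add atoms: none
Why: Ito–Saegusa ring expansion: FeCl3 oxidizes the siloxycyclopropane by one electron, the ring‑fusion bond breaks to a β‑keto radical that takes up chlorine, and acetate removes HCl. One carbon is thereby inserted between C1 and C6 and the C5=C6 enone is in place.

Step 4
Reactants: 5 (5R)-2-methyl-5-(prop-1-en-2-yl)cyclohepta-2,6-dien-1-one
Product: 6 (5R)-5-(3-chloroprop-1-en-2-yl)-2-methylcyclohepta-2,6-dien-1-one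
Conditions: Ca(OCl)2, solid CO2, CH2Cl2/H2O, 0 °C
Reagents that add atoms: calcium hypochlorite [Ca+2].[O-]Cl.[O-]Cl
Why: Ene‑type allylic chlorination by HOCl; only the electron‑rich 1,1‑disubstituted alkene reacts and the double bond moves within the isopropenyl unit, so one methyl (the future C12) becomes CH2Cl. The two enone double bonds are inert.

Step 5
Reactants: 6 (5R)-5-(3-chloroprop-1-en-2-yl)-2-methylcyclohepta-2,6-dien-1-one
Product: 7 2-[(1R)-5-methyl-4-oxocyclohepta-2,5-dien-1-yl]prop-2-enal
Conditions: N‑methylmorpholine N‑oxide, KI (cat.), NaHCO3, MeCN, 40 °C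
Reagents that add atoms: 4-methylmorpholine N-oxide C[N+]1([O-])CCOCC1
Why: Kornblum‑type oxidation with an amine N‑oxide: iodide‑catalysed O‑alkylation of the N‑oxide by the allylic chloride and loss of N‑methylmorpholine give the 2‑substituted acrolein under conditions that spare the dienone.

Step 6
Reactants: 7 2-[(1R)-5-methyl-4-oxocyclohepta-2,5-dien-1-yl]prop-2-enal
Product: 8 2-[(1R)-5-methyl-4-oxocyclohepta-2,5-dien-1-yl]prop-2-enoic acid
Conditions: NaClO2, NaH2PO4, 2‑methylbut‑2‑ene, t‑BuOH/H2O, 0 °C to rt
Reagents that add atoms: sodium chlorite [Na+].[O-]Cl=O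
Why: Pinnick oxidation of the enal to the acrylic acid; 2‑methylbut‑2‑ene scavenges HOCl so the three double bonds are not chlorinated.

Step 7
Reactants: 8 2-[(1R)-5-methyl-4-oxocyclohepta-2,5-dien-1-yl]prop-2-enoic acid
Product: 9 (3aS,8aS)-6-methyl-3-methylidene-3a,4,8,8a-tetrahydro-2H-cyclohepta[b]furan-2,7(3H)-dione
Conditions: camphorsulfonic acid (cat.), CH2Cl2, 0 °C to rt
Reagents that add atoms: none
Why: Acid‑catalysed intramolecular oxa‑Michael addition: the carboxyl adds 5‑exo‑trig to C6, the β‑carbon of the C1 enone, on the β face where its two‑atom tether sits, so the lactone is cis‑fused. The step stores the C5=C6 enone in a form that β‑elimination gives back and turns the monocycle into a bicycle with a convex and a concave face.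

Step 8
Reactants: 9 (3aS,8aS)-6-methyl-3-methylidene-3a,4,8,8a-tetrahydro-2H-cyclohepta[b]furan-2,7(3H)-dione
Product: 10 (3R,3aS,6S,8aS)-3,6-dimethylhexahydro-2H-cyclohepta[b]furan-2,7(3H)-dione
Conditions: H2 (1 atm), Pd/C, EtOAc, rt
Reagents that add atoms: none
Why: Heterogeneous hydrogenation adds H2 syn from the convex α face of the cis‑fused bicycle (the face of H‑6 and H‑7). At the exocyclic alkene this sets C11 (methyl endo); at the enone it sets C10 (methyl β, cis to the C7 branch). Ketone and lactone are not reduced, and neutral conditions keep the two α‑carbonyl centres from epimerizing.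

Step 9
Reactants: 10 (3R,3aS,6S,8aS)-3,6-dimethylhexahydro-2H-cyclohepta[b]furan-2,7(3H)-dione
Product: 13 (2R)-2-[(1R,4S,5S)-4-[(2E)-but-2-enoyl]-4-hydroxy-5-methylcyclohept-2-en-1-yl]propanoic acid, via enone acid 11 (not isolated), via dienyl ether adduct 12 (not isolated)
Conditions: DBU, THF, 0 °C; then [(1E)-1-methoxybuta-1,3-dien-1-yl]lithium (from (1E)-1-methoxybuta-1,3-diene, tert‑butyllithium, THF, −78 to −30 °C), −78 °C; then 1 M HCl, THF/H2O, 0 °C
Reagents that add atoms: (1E)-1-methoxybuta-1,3-diene C=C/C=C/OC; water O
Why: DBU opens the β‑acyloxy ketone by E1cB so that C5 is sp2 again when C1 is attacked (one equivalent of the organolithium is spent on the DBU salt). The α‑lithiated methoxydiene, an acyl anion equivalent made like lithiated methyl vinyl ether, adds 1,2 to the carbonyl from the α face, anti to the adjacent C10 methyl and the C7 branch, which puts the new C–C bond α and the hydroxyl β. Aqueous acid protonates the dienyl ether at its terminus and hydrolyses the oxocarbenium ion to the (E)‑enone.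

Step 10
Reactants: 13 (2R)-2-[(1R,4S,5S)-4-[(2E)-but-2-enoyl]-4-hydroxy-5-methylcyclohept-2-en-1-yl]propanoic acid
Product: 14 (3R,3aS,6S,7R,8S,8aR)-7-[(2E)-but-2-enoyl]-7-hydroxy-8-iodo-3,6-dimethyloctahydro-2H-cyclohepta[b]furan-2-one
Conditions: I2, NaHCO3, MeCN/H2O, 0 °C, dark
Reagents that add atoms: iodine II
Why: Iodine forms the iodonium ion of the C5=C6 alkene reversibly on either face; the carboxylate of the β‑oriented C7 branch captures the α‑iodonium ion at C6 anti to iodine. The closest known reaction type is the iodolactonization of cycloalk‑2‑en‑1‑ylacetic acids to cis‑fused γ‑lactones. The lactone closes in the 5‑exo mode, and the fusion is expected cis because the two‑atom tether from C7 reaches C6 most easily on its own face. C6 (O β) is set by the tether from C7 and C5 (I α) by the anti course of the addition. Three selectivities are needed: 5‑exo over 6‑endo closure, secured by ring size and by the neopentylic, inductively deactivated C5; reaction at C5=C6 and not at the electron‑poor butenoyl double bond; and capture by the carboxylate in preference to a halonium‑induced 1,2‑shift of the allylic ketol, which is disfavoured because it would turn C1 into the carbon of a 1,2‑dione. The iodine ends up anti to the C1 hydroxyl, which lets step 11 replace it with retention.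

Step 11
Reactants: 14 (3R,3aS,6S,7R,8S,8aR)-7-[(2E)-but-2-enoyl]-7-hydroxy-8-iodo-3,6-dimethyloctahydro-2H-cyclohepta[b]furan-2-one
Product: 16 (3R,3aS,6S,7S,8S,8aR)-7-[(2E)-but-2-enoyl]-7-hydroxy-3,6-dimethyl-2-oxooctahydro-2H-cyclohepta[b]furan-8-yl 2-methylpropanoate, via epoxide 15 (not isolated)
Conditions: Cs2CO3, MeCN, 0 °C to rt; then 2‑methylpropanoic acid (excess), 60 °C
Reagents that add atoms: 2-methylpropanoic acid CC(C)C(O)=O
Why: Carbonate deprotonates the ketol hydroxyl, which displaces the anti iodide in a 3‑exo‑tet closure (trans‑iodohydrin to epoxide, inversion at C5). Isobutyric acid then opens the epoxide at C5, the only position open to substitution since C1 is quaternary and α to a carbonyl, with a second inversion. The ester enters as the nucleophile with net retention (O5 α, trans to O1 and O6), so no protecting group or separate acylation is needed.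

## Compound list

1 | (R)‑(−)‑carvone, (5R)-2-methyl-5-(prop-1-en-2-yl)cyclohex-2-en-1-one | CC1=CC[C@@H](C(C)=C)CC1=O | starting material
2 | trimethyl{[(3R)-6-methyl-3-(prop-1-en-2-yl)cyclohexa-1,5-dien-1-yl]oxy}silane | CC1=CC[C@@H](C(C)=C)C=C1O[Si](C)(C)C | intermediate
3 | trimethyl{[(1R,5R,6S)-2-methyl-5-(prop-1-en-2-yl)bicyclo[4.1.0]hept-2-en-1-yl]oxy}silane (cyclopropane anti to the isopropenyl group; the other face isomer reacts alike) | CC1=CC[C@@H](C(C)=C)[C@@H]2C[C@]12O[Si](C)(C)C | intermediate
4 | (5S,6R)-6-chloro-2-methyl-5-(prop-1-en-2-yl)cyclohept-2-en-1-one (configuration at the chlorinated carbon without consequence) | CC1=CC[C@@H](C(C)=C)[C@H](Cl)CC1=O | intermediate (not isolated)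
5 | (5R)-2-methyl-5-(prop-1-en-2-yl)cyclohepta-2,6-dien-1-one | CC1=CC[C@@H](C(C)=C)C=CC1=O | intermediate
6 | (5R)-5-(3-chloroprop-1-en-2-yl)-2-methylcyclohepta-2,6-dien-1-one | CC1=CC[C@@H](C(CCl)=C)C=CC1=O | intermediate
7 | 2-[(1R)-5-methyl-4-oxocyclohepta-2,5-dien-1-yl]prop-2-enal | CC1=CC[C@@H](C(C=O)=C)C=CC1=O | intermediate
8 | 2-[(1R)-5-methyl-4-oxocyclohepta-2,5-dien-1-yl]prop-2-enoic acid | CC1=CC[C@@H](C(C(O)=O)=C)C=CC1=O | intermediate
9 | (3aS,8aS)-6-methyl-3-methylidene-3a,4,8,8a-tetrahydro-2H-cyclohepta[b]furan-2,7(3H)-dione (cis‑fused 12,6‑lactone, 1‑oxo‑9‑ene, 11(13)‑ene) | O=C1C(C)=CC[C@@H]2[C@@H](OC(=O)C2=C)C1 | intermediate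
10 | (3R,3aS,6S,8aS)-3,6-dimethylhexahydro-2H-cyclohepta[b]furan-2,7(3H)-dione | O=C1[C@@H](C)CC[C@@H]2[C@@H](OC(=O)[C@@H]2C)C1 | intermediate
11 | (2R)-2-[(1R,5S)-5-methyl-4-oxocyclohept-2-en-1-yl]propanoic acid (as its DBU salt) | O=C1[C@@H](C)CC[C@@H]([C@@H](C)C(O)=O)C=C1 | intermediate (not isolated)
12 | (2R)-2-[(1R,4S,5S)-4-hydroxy-4-[(1E)-1-methoxybuta-1,3-dien-1-yl]-5-methylcyclohept-2-en-1-yl]propanoic acid (as its dilithium salt) | C=C/C=C(OC)\[C@]1(O)[C@@H](C)CC[C@@H]([C@@H](C)C(O)=O)C=C1 | intermediate (not isolated)
13 | (2R)-2-[(1R,4S,5S)-4-[(2E)-but-2-enoyl]-4-hydroxy-5-methylcyclohept-2-en-1-yl]propanoic acid | C/C=C/C(=O)[C@]1(O)[C@@H](C)CC[C@@H]([C@@H](C)C(O)=O)C=C1 | intermediate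
14 | (3R,3aS,6S,7R,8S,8aR)-7-[(2E)-but-2-enoyl]-7-hydroxy-8-iodo-3,6-dimethyloctahydro-2H-cyclohepta[b]furan-2-one (5α‑iodide) | C/C=C/C(=O)[C@]1(O)[C@@H](C)CC[C@@H]2[C@@H](OC(=O)[C@@H]2C)[C@@H]1I | intermediate
15 | 1β,5β‑epoxide of the lactone: 7-[(2E)-but-2-enoyl]-7,8-epoxy-3,6-dimethyloctahydro-2H-cyclohepta[b]furan-2-one, epoxide oxygen on the lactone face | C/C=C/C(=O)[C@]1(O3)[C@@H](C)CC[C@@H]2[C@@H](OC(=O)[C@@H]2C)[C@H]13 | intermediate (not isolated)
16 | (3R,3aS,6S,7S,8S,8aR)-7-[(2E)-but-2-enoyl]-7-hydroxy-3,6-dimethyl-2-oxooctahydro-2H-cyclohepta[b]furan-8-yl 2-methylpropanoate (CNP0149747.1; xanthane numbering 1S,5S,6R,7S,10S,11R) | C/C=C/C(=O)[C@]1(O)[C@@H](C)CC[C@@H]2[C@@H](OC(=O)[C@@H]2C)[C@@H]1OC(=O)C(C)C | target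

## Step count and risks

Total steps: 11. Longest linear sequence: 11 (from (R)‑carvone; the route is linear).

**Step 10 (key step).** The flexible seven‑membered ring may allow capture of the iodonium ion in the 6‑endo sense or on the α face (trans‑fused lactone), or a halonium‑induced 1,2‑shift of the allylic ketol. Fallback, from 13 and back at 16: the C5 oxygen is brought in as the electrophile and the substitution is moved to C6. Epoxidation of 13 with m‑chloroperbenzoic acid (CH2Cl2, NaHCO3) would give, beside its β isomer, α‑epoxy acid F1. Camphorsulfonic acid lets the carboxyl of F1 open the epoxide at C6 with inversion to hydroxy lactone F2; the β‑epoxide cannot lactonize and is removed here. Isobutyric anhydride and 4‑(dimethylamino)pyridine then acylate the secondary C5 hydroxyl of F2, not the tertiary one, to give 16.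

**Step 11.** Substitution at the neopentylic C5 may be slow, which would leave room for acid‑induced rearrangement of the epoxy ketone (acyl shift) or for attack by adventitious water. Fallback, from 13 and back at 16: OsO4 (catalytic) with N‑methylmorpholine N‑oxide should dihydroxylate C5=C6 on the α face, anti to the allylic C1 hydroxyl and the C7 branch, to triol acid F3. Mitsunobu lactonization (PPh3, diisopropyl azodicarboxylate) activates the less hindered C6 hydroxyl and closes the lactone with inversion at C6 to hydroxy lactone F2, which is acylated as above to 16.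

**Step 9.** The basic organolithium may enolize the enone in place of adding to it; lithiation of the diene may be incomplete or accompanied by addition of tert‑butyllithium; and the face selectivity rests on the C10 methyl and a remote branch in a flexible ring. Fallback, from 11 (made from 10 with DBU) and back at 13: the smaller lithiated methoxyallene (methoxyallene, n‑butyllithium, with CeCl3) adds to give allenyl ether F4, which aqueous acid hydrolyses to vinyl ketone F5. Cross‑metathesis of F5 with (Z)‑but‑2‑ene and the second‑generation Grubbs catalyst then installs the terminal methyl group to give 13.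

**Step 8.** Face discrimination at C10 may be poor because C9=C10 is two bonds from the ring fusion, and Pd may shift the exocyclic double bond into the lactone ring. Fallback, from 9 and back at 10: RhCl(PPh3)3 and H2 reduce only the exocyclic alkene from the convex face to enone lactone F6. Conjugate reduction of F6 with LiBH(sec‑Bu)3 at −78 °C gives the enolate towards C10 only, and protonation by 2,6‑di‑tert‑butyl‑4‑methylphenol on the convex face gives 10.

**Step 7.** The conjugate‑addition equilibrium may be unfavourable, equilibration may lead to the trans‑fused lactone, or acid may isomerize the dienone. Fallback, from 8 and back at 11: nucleophilic epoxidation (H2O2, NaOH, MeOH, 0 °C) on the α face, anti to the C7 branch, gives epoxy acid F7. On acidification its carboxyl opens the epoxide at C6 with inversion to hydroxy lactone F8, cis‑fused by necessity. Hydrogenation with [Ir(cod)(PCy3)(py)]PF6, where the C5 hydroxyl directs delivery to the α face, gives F9, and acetylation (Ac2O, 4‑(dimethylamino)pyridine) gives acetate F10. SmI2 (THF/MeOH, −78 °C) removes the α‑acetoxy group, and the C1 enolate so formed expels the lactone carboxylate to give 11.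

## Further compounds

F1 | step 10 | (2R)-2-[(1S,4S,5S)-4-[(2E)-but-2-enoyl]-4-hydroxy-5-methyl-2α,3α-epoxycycloheptyl]propanoic acid (5α,6α‑epoxide of 13) | C/C=C/C(=O)[C@]1(O)[C@@H](C)CC[C@@H]([C@@H](C)C(O)=O)[C@@H]2O[C@H]12
F2 | step 10 | 5α‑hydroxy lactone, 7-[(2E)-but-2-enoyl]-7,8-dihydroxy-3,6-dimethyloctahydro-2H-cyclohepta[b]furan-2-one (16 without the isobutyryl group) | C/C=C/C(=O)[C@]1(O)[C@@H](C)CC[C@@H]2[C@@H](OC(=O)[C@@H]2C)[C@@H]1O
F3 | step 11 | triol acid, 5α,6α‑diol of 13 | C/C=C/C(=O)[C@]1(O)[C@@H](C)CC[C@@H]([C@@H](C)C(O)=O)[C@H](O)[C@@H]1O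
F4 | step 9 | (2R)-2-[(1R,4S,5S)-4-hydroxy-4-(1-methoxypropa-1,2-dien-1-yl)-5-methylcyclohept-2-en-1-yl]propanoic acid | C=C=C(OC)[C@]1(O)[C@@H](C)CC[C@@H]([C@@H](C)C(O)=O)C=C1
F5 | step 9 | (2R)-2-[(1R,4S,5S)-4-hydroxy-5-methyl-4-(prop-2-enoyl)cyclohept-2-en-1-yl]propanoic acid | C=CC(=O)[C@]1(O)[C@@H](C)CC[C@@H]([C@@H](C)C(O)=O)C=C1
F6 | step 8 | (3R,3aS,8aS)-3,6-dimethyl-3a,4,8,8a-tetrahydro-2H-cyclohepta[b]furan-2,7(3H)-dione | O=C1C(C)=CC[C@@H]2[C@@H](OC(=O)[C@@H]2C)C1
F7 | step 7 | 5α,6α‑epoxide of acid 8 | O=C1C(C)=CC[C@@H](C(=C)C(O)=O)[C@@H]2O[C@H]12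
F8 | step 7 | 5α‑hydroxy derivative of lactone 9 | O=C1C(C)=CC[C@@H]2[C@@H](OC(=O)C2=C)[C@@H]1O
F9 | step 7 | 5α‑hydroxy derivative of keto lactone 10 | O=C1[C@@H](C)CC[C@@H]2[C@@H](OC(=O)[C@@H]2C)[C@@H]1O
F10 | step 7 | 5α‑acetoxy derivative of keto lactone 10 | O=C1[C@@H](C)CC[C@@H]2[C@@H](OC(=O)[C@@H]2C)[C@@H]1OC(C)=O
A1 | alternative 1 | methyl (2R,3R,6S)-3-ethenyl-2,6-dimethyl-7-oxonon-8-enoate | C=CC(=O)[C@@H](C)CC[C@H](C=C)[C@@H](C)C(=O)OC
A2 | alternative 1 | methyl (2R)-2-[(1R,5S)-5-methyl-4-oxocyclohept-2-en-1-yl]propanoate | O=C1[C@@H](C)CC[C@@H]([C@@H](C)C(=O)OC)C=C1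
A3 | alternative 2 | cis‑fused 3,6-dimethylhexahydro-1-benzofuran-2,7-dione (six‑membered keto lactone; methyl groups as in 10) | O=C1[C@@H](C)CC[C@@H]2[C@H]1OC(=O)[C@@H]2C
A4 | alternative 2 | 7-hydroxy-3,6-dimethyl-7-[(3E)-2-oxopent-3-enoyl]hexahydro-1-benzofuran-2-one (hydroxyl on the lactone face) | C/C=C/C(=O)C(=O)[C@]1(O)[C@@H](C)CC[C@@H]2[C@H]1OC(=O)[C@@H]2C
A5 | alternative 2 | 7-[(2E)-but-2-enoyl]-7-hydroxy-3,6-dimethylhexahydro-2H-cyclohepta[b]furan-2,8(3H)-dione (5‑ketone of the target skeleton) | C/C=C/C(=O)[C@]1(O)[C@@H](C)CC[C@@H]2[C@@H](OC(=O)[C@@H]2C)C1=O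
A6 | alternative 3 | 3-bromo-2-oxopropyl (2R,3E,5E)-2-methylhepta-3,5-dienoate | C/C=C/C=C/[C@@H](C)C(=O)OCC(=O)CBr
A7 | alternative 3 | cis‑fused 3,6-dimethyl-3,3a,6,7-tetrahydro-2H-cyclohepta[b]furan-2,8(8aH)-dione (5‑oxo‑8‑ene cycloadduct) | O=C1C[C@@H](C)C=C[C@@H]2[C@H]1OC(=O)[C@@H]2C
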